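At the first moment Thursday's closed flask holds no product and so no idle adduct, and its rate follows the free starting material, which the balance later withdraws.

| flask | starting material | reagent | remark | time |
|---|---|---|---|---|
| Monday's | 0.020 M | 0.100 M | one stirred flow tank at steady state, fed with the mixture as stated, mean residence time 1.0 h |  |
| Tuesday's | 0.020 M | 0.100 M | a single well-mixed tank run continuously and read at steady state, 10.0 h in it on average |  |
| Thursday's | 0.020 M | 0.100 M | everything together in a closed stirred flask, run for 1.0 h | 1.0 h |
| Friday's | 0.020 M | 0.100 M (fed, over 0.800 h) | all but reagent at the start; reagent goes in evenly over 0.800 h, the run ends at 1.0 h | 1.0 h |

    starting material + reagent → product, rate k1*[starting material]^1.5*[reagent] (k1 = 0.0972 M⁻¹·⁵ s⁻¹)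
    starting material + product ⇌ idle adduct, settled at all times (K2 = 87 M⁻¹)

1. the set-up with the highest amount of product at the outlet or at the end, in percent of the starting material put in ("none" if the first two lie within 2 percentage points) (Monday's / Tuesday's / Thursday's / Friday's / none)
2. amount of product at the outlet or at the end, in percent of the starting material put in, Monday's
3. amount of product at the outlet or at the end, in percent of the starting material put in, Tuesday's
4. amount of product at the outlet or at the end, in percent of the starting material put in, Thursday's
5. amount of product at the outlet or at the end, in percent of the starting material put in, Friday's

- percentages count the starting material that a species holds: one idle adduct counts as two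
- product is meant together with its idle adduct
- the stated concentrations are those of everything mixed, before any reaction; amounts are the same in each set-up
- the feed brings no volume worth counting
- in an amount of product, one idle adduct counts as one product
- run time (Thursday's): 1.0 h

I reckon Thursday's flask, where the starting material is the limiting reagent, with 0.020 M against 0.100 M of reagent. Let S be the starting material not yet turned to product, free or bound, and f the part of S that is free. With P for free product and K for the equilibrium constant, the balance gives f = 1/(1 + K·P). The rate is its constant times reagent times fS to the power 1.50. If f and the reagent are held fixed, this integrates by hand.

For a ceiling I set f to 1 and keep the reagent at its full charge, which gives 91.7% product in Thursday's flask at 1.0 h. For a floor I note that P stays within the charge, so f stays at or above 0.365: the floor share, a lower bound on the part of the unconverted starting material that is free. With reagent at its lower bound, 0.0800 M, the floor is 51.5%. Feeding the ceiling back limits P and the reagent used up to 1.0 h, so over that time f stays above 0.385 and the reagent above 0.0817 M. That lifts the floor to 54.5%, and there my hand stops. I give no figure for the other set-ups.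

The forecast gives 57%, 83%, 76% and 66% from Monday's to Friday's, which puts its Thursday's figure inside my bracket, enters Thursday's as best, yet says “on the numbers as asked, Tuesday's is actually highest”.

The simulation gives 56.9%, 83.1%, 75.9% and 66.4% in that order, so the best is Tuesday's.

Thursday's 75.9% lies inside my bracket, and its free share at 1.00 h reads 0.476, above the floor share. The neighbouring flask is Thursday's with 0.080 M of starting material. There the floor share falls to 0.126, the ceiling is 97.2%, and the first floor is 8.26%. That flask gives 67.1%, between its floor and its ceiling, with a free share at 1.00 h reading 0.252.

(Its constants are invented.)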